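What stands in the south flask at 2.0 h, and which remedy adds the most L in the 40 min after it?

| flask | G | temperature | remark | time |
|---|---|---|---|---|
| south | 0.80 M | 0 °C | the very flask that is asked about, followed so far |  |
| north-west | 0.54 M | −5 °C | run made earlier |  |
| flask | 0.80 M | 0 °C |  | 2.0 h |

| run | time / min | L / % |
|---|---|---|
| south | 8.00 | 14.0 |
| south | 12.0 | 14.3 |
| south | 20.0 | 13.8 |
| south | 40.0 | 13.5 |
| south | 60.0 | 13.1 |
| south | 90.0 | 14.2 |
| north-west | 0.833 | 6.2 |
| north-west | 2.50 | 10.9 |
| north-west | 4.00 | 10.5 |
| north-west | 6.00 | 10.9 |
| north-west | 10.0 | 9.1 |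
| north-west | 12.0 | 9.5 |

(readings scatter by 0.5 percentage points)

- teal: at 2.0 h raise the temperature by 15 K, then wait 40 min
- amber: at 2.0 h take out 90% of the L then present, then wait 40 min
- red: at 2.0 h add G, 50.0% of the amount charged, then wait 40 min
- blue: change nothing and wait 40 min more

- L, in percent of the G first charged, at 2.0 h
- the remedy with the largest gain of L, or "none" below 2 percentage points (teal / amber / red / blue / none)
- L present, with what was taken out counted in, in percent of the G first charged, after red
- L present, with what was taken out counted in, in percent of the G first charged, after blue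

- what is taken out of L is counted as made
- additions bring no volume worth counting

The south run goes flat from 8.00 min on, averaging 13.8%. The north-west run does not stay flat: it averages 10.8% from 2.50 min to 6.00 min, then 9.30% at 10.0 min and 12.0 min, a drop of 1.5 percentage points against a scatter of 0.5 points, so I take the later figure as its level. So I put the south flask at 13.8% now and after blue.

I carry one number, the level ratio 1.49: the flat level of the south run divided by the late level of the north-west run. If the share of G ending as L does not depend on the charge, this ratio is what each step from −5 °C to 0 °C multiplies the level by. Teal's 15 K is 3 such steps, which gives 45.3%, a gain of 31 points. The same share of a larger charge gives 20.7% after red, and amber gives 24.5%. I therefore choose teal, whose level stands higher than either.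

But one number is not enough: the runs also differ in charge, by a factor of 1.48, and a level rising with charge would fit them too. So the level after heating is the thing to watch.

The forecast gives 13.8% now, 13.8% after blue and 27.5% after red, and it names red, holding that “temperature has little effect and teal gains little”. There we part.

The south flask gives 13.5% at 2.0 h, 13.5% after blue and 19.4% after red. The best remedy is teal, which gains 20 points, against 11 points for amber and 5.9 points for red.

    L ⇌ X (K = 0.130, k = 0.0130 s⁻¹, Ea = 75.0 kJ mol⁻¹, ΔH = −36.0 kJ mol⁻¹)
    G ⇌ L (K = 0.430, k = 0.00420 s⁻¹, Ea = 87.0 kJ mol⁻¹, ΔH = 31.0 kJ mol⁻¹)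
    2 G ⇌ E (K = 0.620 L mol⁻¹, k = 7.00 × 10⁻⁴ L mol⁻¹ s⁻¹, Ea = 46.0 kJ mol⁻¹, ΔH = −26.0 kJ mol⁻¹)
    G ⇌ Q (K = 1.40, k = 0.0130 s⁻¹, Ea = 74.0 kJ mol⁻¹, ΔH = −49.0 kJ mol⁻¹)
    (constants at 0 °C)

In the south flask at 120 min, the forward half-life of G by the step to L alone is 2.8 min, much shorter than the 2.0 h allowed. At 1200 min the flask still stands at 13.5%, so what I see is a balance (thermodynamic control). On the neighbour flask kept at 15 °C, 3 steps of 1.49 from 13.8% give 45.6%, and that flask stands at 33.8% at 2.0 h.

The runs stem from a simulated flask from invented constants, and the scatter is random.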